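**Plan**
- Retrosynthesis: the two phenols go back to benzyl ethers and the C2=C3 bond to a flavanone. Ring C is then cut at C4–C4a (aryl ketone), at O1–C2 (benzylic aryl ether) and at C2–C3 (β-hydroxy ester).
- Forward: rings B and A are bought intact. C2–C3 is made first (Reformatsky addition to the tetramethoxybenzaldehyde), O1–C2 second (Mitsunobu etherification with 3,5-bis(benzyloxy)phenol), and ring C closes last by intramolecular Friedel–Crafts acylation. Dehydrogenation and debenzylation finish.
- Enabling feature: at the flavanone level C2 is an sp3 benzylic carbon, so O1–C2 is an ordinary ether that can be made before ring C exists. C4a is one of two symmetry-equivalent CH carbons of the 3,5-dioxygenated aryloxy ring A, each ortho to O1, ortho to one benzyloxy group and para to the other.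
- The carboxyl group travels as an allyl ester and is released by palladium catalysis under neutral conditions, because the C2–O1 ether is sensitised to acid by the 2'- and 4'-methoxy groups and to base by the β-carbonyl.
- Stereochemistry: the target has no stereocentre. C2 is racemic from compound 4 to compound 10 and becomes planar in the dehydrogenation.

Key step: step 4

Assumption: compounds 1, 2 and 5 are taken to be purchasable. Atom labels follow flavonoid numbering (O1, C2, C3, C4, C4a, C5 to C8, C8a; primed numbers for ring B).

Step 1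
Reactants: 1 2,3,4,5-tetramethoxybenzaldehyde; 2 allyl bromoacetate
Product: 4 racemic allyl 3-hydroxy-3-(2,3,4,5-tetramethoxyphenyl)propanoate, via allyl (bromozincio)acetate 3 (not isolated)
Conditions: Zn dust (Me3SiCl-activated), THF, 40 °C; then sat. aq NH4Cl
Reagents that add atoms: none
Why: Reformatsky reaction: zinc inserts into the C–Br bond of 2 to give the zinc enolate 3, which adds to the aldehyde of 1 without touching the allyl ester, forming C2–C3 and a racemic carbinol centre that needs no control because it is later made planar.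

Step 2
Reactants: 4 racemic allyl 3-hydroxy-3-(2,3,4,5-tetramethoxyphenyl)propanoate; 5 3,5-bis(benzyloxy)phenol
Product: 6 racemic allyl 3-[3,5-bis(benzyloxy)phenoxy]-3-(2,3,4,5-tetramethoxyphenyl)propanoate
Conditions: PPh3, DIAD, toluene, 0 °C to rt
Reagents that add atoms: none
Why: Mitsunobu reaction: PPh3/DIAD activates the secondary benzylic hydroxyl and the phenol 5 (pKa near 9, acidic enough for the betaine) displaces it as phenoxide to form the O1–C2 ether, the centre remaining racemic whether substitution runs by direct displacement or through an ion pair.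

Step 3
Reactants: 6 racemic allyl 3-[3,5-bis(benzyloxy)phenoxy]-3-(2,3,4,5-tetramethoxyphenyl)propanoate
Product: 7 racemic 3-[3,5-bis(benzyloxy)phenoxy]-3-(2,3,4,5-tetramethoxyphenyl)propanoic acid
Conditions: Pd(PPh3)4 (5 mol%), morpholine, THF, rt; aq. citric acid work-up
Reagents that add atoms: none
Why: Tsuji–Trost deallylation: zerovalent palladium ionises the allyl ester and morpholine traps the allyl group, so the acid is set free under neutral conditions that spare the acid-sensitive benzylic aryl ether and avoid an enolate-forming base that could expel the phenoxide.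

Step 4
Reactants: 7 racemic 3-[3,5-bis(benzyloxy)phenoxy]-3-(2,3,4,5-tetramethoxyphenyl)propanoic acid
Product: 9 racemic 5,7-bis(benzyloxy)-2-(2,3,4,5-tetramethoxyphenyl)chroman-4-one, via mixed carboxylic trifluoroacetic anhydride 8 (not isolated)
Conditions: (CF3CO)2O (1.5 equiv), CH2Cl2, 0 °C; then sat. aq NaHCO3
Reagents that add atoms: none
Why: Trifluoroacetic anhydride converts the acid into mixed anhydride 8, an acylium equivalent that is attacked by ring A at the carbon ortho to O1; loss of a proton from the arenium ion and of trifluoroacetate gives the aryl ketone. This is the intramolecular Friedel–Crafts acylation by which 3-aryloxypropanoic acids are routinely closed to chroman-4-ones. Ring C closes in a 6-exo-trig mode at the acyl carbon, forming C4–C4a. No stereocentre is created and the racemic C2 centre is not touched. The step needs site selectivity on ring A and chemoselectivity against ring B: the two carbons ortho to O1 are the only ones the tether reaches and are equivalent by symmetry, each ortho to one and para to the other benzyloxy group, whereas closure onto C6' of ring B would give a strained five-membered indanone on a less activated ring. Low temperature, a small excess of anhydride and a bicarbonate quench should keep the trifluoroacetic acid formed from ionising the C2–O1 benzylic ether or cleaving the benzyl ethers.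

Step 5
Reactants: 9 racemic 5,7-bis(benzyloxy)-2-(2,3,4,5-tetramethoxyphenyl)chroman-4-one
Product: 11 5,7-bis(benzyloxy)-2-(2,3,4,5-tetramethoxyphenyl)-4H-chromen-4-one, via 3-iodoflavanone 10 (not isolated)
Conditions: I2 (10 mol%), DMSO, 110 °C
Reagents that add atoms: none
Why: Iodine-mediated dehydrogenation of a flavanone: α-iodination at C3 through the enol gives 10, which loses HI across C2–C3 to the aromatic 4-pyranone while dimethyl sulfoxide reoxidises HI to I2, and the racemic C2 centre disappears; any 2'-hydroxychalcone from ring opening re-closes under the same conditions, and partial loss of the 5-O-benzyl group would be harmless because step 6 removes it anyway.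

Step 6
Reactants: 11 5,7-bis(benzyloxy)-2-(2,3,4,5-tetramethoxyphenyl)-4H-chromen-4-one
Product: 12 5,7-dihydroxy-2-(2,3,4,5-tetramethoxyphenyl)-4H-chromen-4-one (5,7-dihydroxy-2',3',4',5'-tetramethoxyflavone)
Conditions: H2 (1 atm), 10% Pd/C, EtOAc–MeOH, rt
Reagents that add atoms: none
Why: Hydrogenolysis of aryl benzyl ethers over palladium on carbon at room temperature is faster than reduction of the conjugated, vinylogous-ester C2=C3 bond of a flavone, and the methyl ethers are inert, so both phenols should be unveiled cleanly if the reaction is stopped at full debenzylation.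

**Compound list**
1 | 2,3,4,5-tetramethoxybenzaldehyde | COc1cc(C=O)c(OC)c(OC)c1OC | starting material
2 | allyl bromoacetate (prop-2-enyl 2-bromoacetate) | C=CCOC(=O)CBr | starting material
3 | allyl (bromozincio)acetate, Reformatsky reagent drawn in its C-bound form, not isolated | C=CCOC(=O)C[Zn]Br | intermediate
4 | racemic allyl 3-hydroxy-3-(2,3,4,5-tetramethoxyphenyl)propanoate | COc1cc(C(O)CC(=O)OCC=C)c(OC)c(OC)c1OC | intermediate
5 | 3,5-bis(benzyloxy)phenol | Oc1cc(OCc2ccccc2)cc(OCc2ccccc2)c1 | starting material
6 | racemic allyl 3-[3,5-bis(benzyloxy)phenoxy]-3-(2,3,4,5-tetramethoxyphenyl)propanoate | COc1cc(C(CC(=O)OCC=C)Oc2cc(OCc3ccccc3)cc(OCc3ccccc3)c2)c(OC)c(OC)c1OC | intermediate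
7 | racemic 3-[3,5-bis(benzyloxy)phenoxy]-3-(2,3,4,5-tetramethoxyphenyl)propanoic acid | COc1cc(C(CC(=O)O)Oc2cc(OCc3ccccc3)cc(OCc3ccccc3)c2)c(OC)c(OC)c1OC | intermediate
8 | racemic 3-[3,5-bis(benzyloxy)phenoxy]-3-(2,3,4,5-tetramethoxyphenyl)propanoic trifluoroacetic anhydride, not isolated | COc1cc(C(CC(=O)OC(=O)C(F)(F)F)Oc2cc(OCc3ccccc3)cc(OCc3ccccc3)c2)c(OC)c(OC)c1OC | intermediate
9 | racemic 5,7-bis(benzyloxy)-2-(2,3,4,5-tetramethoxyphenyl)chroman-4-one | COc1cc(C2CC(=O)c3c(OCc4ccccc4)cc(OCc4ccccc4)cc3O2)c(OC)c(OC)c1OC | intermediate
10 | 5,7-bis(benzyloxy)-3-iodo-2-(2,3,4,5-tetramethoxyphenyl)chroman-4-one, racemic mixture of diastereomers, not isolated | COc1cc(C2Oc3cc(OCc4ccccc4)cc(OCc4ccccc4)c3C(=O)C2I)c(OC)c(OC)c1OC | intermediate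
11 | 5,7-bis(benzyloxy)-2-(2,3,4,5-tetramethoxyphenyl)-4H-chromen-4-one | COc1cc(-c2cc(=O)c3c(OCc4ccccc4)cc(OCc4ccccc4)cc3o2)c(OC)c(OC)c1OC | intermediate
12 | 5,7-dihydroxy-2-(2,3,4,5-tetramethoxyphenyl)-4H-chromen-4-one | COc1cc(-c2cc(=O)c3c(O)cc(O)cc3o2)c(OC)c(OC)c1OC | target

**Total step count:** 6
**Longest linear sequence:** 6 steps (1 to 12)

**Steps most likely to fail**

1. Step 2 (Mitsunobu etherification). The risk is dehydration of the activated β-hydroxy ester towards the conjugated cinnamate, since the ester acidifies the C3 hydrogens and the electron-rich ring B stabilises positive charge at C2. A second risk is alkylation of the electron-rich phenol through carbon instead of oxygen. The fallback sets out from 1 and comes back to the route at 7; it removes the carbonyl from the chain during ether formation. Allylmagnesium bromide in THF at 0 °C should convert 1 into racemic 1-(2,3,4,5-tetramethoxyphenyl)but-3-en-1-ol F1. Mitsunobu coupling of this alcohol, which has no carbonyl-activated hydrogens, with 5 (PPh3, DIAD) should give racemic 1-[1-[3,5-bis(benzyloxy)phenoxy]but-3-enyl]-2,3,4,5-tetramethoxybenzene F2. Dihydroxylation (K2OsO4·2H2O cat., N-methylmorpholine N-oxide, acetone–water) would give 4-[3,5-bis(benzyloxy)phenoxy]-4-(2,3,4,5-tetramethoxyphenyl)butane-1,2-diol F3 as a diastereomer mixture. Cleavage with NaIO4 would give racemic 3-[3,5-bis(benzyloxy)phenoxy]-3-(2,3,4,5-tetramethoxyphenyl)propanal F4, which would be oxidised at once under buffered Pinnick conditions (NaClO2, NaH2PO4, 2-methylbut-2-ene, tert-butanol–water) to acid 7.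

2. Step 4 (key step). The risk is ionisation of the C2–O1 bond by the trifluoroacetic acid released, followed by loss of the phenol through elimination or its re-attachment through carbon. Trifluoroacetylation of ring A could also compete. The fallback sets out from 1 and comes back to the route at 11; it builds ring C by the chalcone route, with no acid. Claisen–Schmidt condensation of 1 with commercial 1-[2,4-bis(benzyloxy)-6-hydroxyphenyl]ethanone F5 (KOH, EtOH, rt) should give (E)-1-[2,4-bis(benzyloxy)-6-hydroxyphenyl]-3-(2,3,4,5-tetramethoxyphenyl)prop-2-en-1-one F6. Heating F6 with catalytic I2 in DMSO should bring about oxa-Michael closure to flavanone 9 in the flask and its dehydrogenation, delivering 11.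

3. Step 5 (dehydrogenation). The risk is electrophilic iodination of the electron-rich ring A and cleavage of benzyl ethers by hydrogen iodide at the temperature needed, giving mixtures that are hard to purify. The fallback sets out from 9 and comes back to the route at 11; it replaces the halogen-based oxidation by a palladium-mediated one. Soft enolisation of 9 with Me3SiOTf and Et3N in CH2Cl2 at 0 °C should give racemic [5,7-bis(benzyloxy)-2-(2,3,4,5-tetramethoxyphenyl)-2H-chromen-4-yl]oxy-trimethylsilane F7. Saegusa–Ito oxidation of F7 with Pd(OAc)2 (divalent palladium, one equivalent) in MeCN at room temperature should then give 11.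

**Further compounds**
F1 | step 2 | racemic 1-(2,3,4,5-tetramethoxyphenyl)but-3-en-1-ol | COc1cc(C(O)CC=C)c(OC)c(OC)c1OC
F2 | step 2 | racemic 1-[1-[3,5-bis(benzyloxy)phenoxy]but-3-enyl]-2,3,4,5-tetramethoxybenzene | COc1cc(C(CC=C)Oc2cc(OCc3ccccc3)cc(OCc3ccccc3)c2)c(OC)c(OC)c1OC
F3 | step 2 | 4-[3,5-bis(benzyloxy)phenoxy]-4-(2,3,4,5-tetramethoxyphenyl)butane-1,2-diol, diastereomer mixture | COc1cc(C(CC(O)CO)Oc2cc(OCc3ccccc3)cc(OCc3ccccc3)c2)c(OC)c(OC)c1OC
F4 | step 2 | racemic 3-[3,5-bis(benzyloxy)phenoxy]-3-(2,3,4,5-tetramethoxyphenyl)propanal | COc1cc(C(CC=O)Oc2cc(OCc3ccccc3)cc(OCc3ccccc3)c2)c(OC)c(OC)c1OC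
F5 | step 4 | 1-[2,4-bis(benzyloxy)-6-hydroxyphenyl]ethanone (purchased) | CC(=O)c1c(O)cc(OCc2ccccc2)cc1OCc1ccccc1
F6 | step 4 | (E)-1-[2,4-bis(benzyloxy)-6-hydroxyphenyl]-3-(2,3,4,5-tetramethoxyphenyl)prop-2-en-1-one | COc1cc(/C=C/C(=O)c2c(O)cc(OCc3ccccc3)cc2OCc2ccccc2)c(OC)c(OC)c1OC
F7 | step 5 | racemic [5,7-bis(benzyloxy)-2-(2,3,4,5-tetramethoxyphenyl)-2H-chromen-4-yl]oxy-trimethylsilane | COc1cc(C2C=C(O[Si](C)(C)C)c3c(OCc4ccccc4)cc(OCc4ccccc4)cc3O2)c(OC)c(OC)c1OC
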